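**Plan**
- Retrosynthesis: the acetate and the enol ether C14=C15 (from a 15,16-lactone) are cut first, then O9–C13 (5-exo epoxide opening) and C11–C12 (spiro-oxirane plus allyl dianion). Next come C9=C11 and the C6 oxygen, back to a C14 decalin enone, then C3–C4 (ring A), and last C10–C1 and C10–C20 (two enolate alkylations of (R)-carvone).
- Forward: ring B is carvone, then quaternary C10, ring A (step 3), removal of the C2 helper, adjustment of C6/C8/C9, the side chain, the tetrahydrofuran ring, the dihydrofuran ring and the acetate.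
- Enabling feature: C4 with C18/C19 on C5 is the hydrated isopropenyl group of carvone (carvone C=O becomes C9, its ring methyl C17). Hydrogen-atom transfer to that group gives the tertiary C4 radical, which closes ring A (C1–C2–C3–C4–C5–C10) on the CH2 terminus (C3) of an acrylate arm on C10. The CO2Me helper on C2 is then removed by decarboxylation.
- Stereochemistry: C5 from (R)-carvone; C10 by alkylation anti to the isopropenyl group; C8 thermodynamic (equatorial methyl next to the C9 ketone); C6 by hydride from the α-face; C9 by α-face epoxidation of the 9(11)-alkene; C13 by catalyst-controlled epoxidation and inversion in the ring closure.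

Key step: step 3

Remark: locants and α/β follow labdane numbering (C17 = CH3 on C8, C18/C19 = CH3 on C4, C20 = CH3 on C10, C11–C16 = side chain). All bicyclic compounds have 5α-H and 10β-CH3. Compounds 2, 5, 6 and 18 are carried as epimer mixtures at centres that are destroyed later (C10-H of 2, C2 of 5 and 6, C15 of 18).

**Step 1**
Reactants: 1 (R)-(−)-carvone
Product: 2 (5R,6S)-2,6-dimethyl-5-(prop-1-en-2-yl)cyclohex-2-en-1-one (trans-6-methylcarvone, with some 6-epimer)
Conditions: LiN(i-Pr)2, THF, −78 °C; MeI, −78 to 0 °C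
Reagents that add atoms: iodomethane, CI
Why: Kinetic α′-deprotonation of the enone and C-methylation of the lithium enolate (enolate alkylation), mainly anti to the isopropenyl group; the new centre is planarised again in step 2, so its ratio is immaterial.

**Step 2**
Reactants: 2 trans-6-methylcarvone; 3 methyl 2-(bromomethyl)prop-2-enoate
Product: 4 methyl 2-{[(1S,6S)-1,3-dimethyl-2-oxo-6-(prop-1-en-2-yl)cyclohex-3-en-1-yl]methyl}prop-2-enoate
Conditions: LiN(i-Pr)2, THF, −78 to −10 °C; then 3, −78 to −20 °C
Reagents that add atoms: none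
Why: Second enolate alkylation at the same carbon with the SN2′-reactive allylic bromide; the electrophile should enter anti to the isopropenyl group on C5, which sets quaternary C10 with the methyl cis and the acrylate arm trans to the isopropenyl group.

**Step 3**
Reactants: 4 acrylate-armed carvone
Product: 5 methyl (4aS,8aS)-4,4,7,8a-tetramethyl-8-oxo-1,2,3,4,4a,5,8,8a-octahydronaphthalene-2-carboxylate (C2 epimers)
Conditions: Fe(acac)3 (50 mol %), PhSiH3 (2.5 equiv), EtOH/(CH2OH)2 5:1, degassed, 60 °C
Reagents that add atoms: none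
Why: Hydrogen-atom transfer from the iron hydride formed from Fe(acac)3 and PhSiH3 to the electron-rich 1,1-disubstituted isopropenyl group gives the tertiary C4 radical, which adds to the unsubstituted terminus (C3) of the 2-substituted acrylate; the α-ester radical at C2 is reduced by divalent iron to the enolate and protonated by ethanol. The closest known reaction type is the iron-hydride reductive olefin coupling (MHAT-initiated Giese reaction) in its intramolecular form. Ring A closes in the 6-endo-trig mode, because attack at C3 gives the ester-stabilised radical, whereas the 5-exo alternative would have to attack the fully substituted C2 and leave a primary radical. C4 becomes a quaternary, non-stereogenic carbon, the new centre at C2 is inconsequential (removed in step 5), and the trans ring fusion follows from the existing C5 and C10 centres, whose two arms are trans-diequatorial on ring B. The step needs hydrogen-atom transfer to the isopropenyl group and not to the acrylate or the ring enone; the preference of the metal hydride for electron-rich 1,1-disubstituted alkenes should secure this, and the ring enone cannot be reached by the C4 radical (a four-membered ring would result).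

**Step 4**
Reactants: 5 bicyclic ester
Product: 6 (4aS,8aS)-4,4,7,8a-tetramethyl-8-oxo-1,2,3,4,4a,5,8,8a-octahydronaphthalene-2-carboxylic acid (C2 epimers)
Conditions: LiOH, THF/MeOH/H2O, 40 °C; then 1 M HCl
Reagents that add atoms: lithium hydroxide, [Li+].[OH-]
Why: Ester saponification, which leaves the enone and the ring-fusion centres untouched.

**Step 5**
Reactants: 6 bicyclic acid
Product: 7 (4aS,8aS)-2,5,5,8a-tetramethyl-4a,5,6,7,8,8a-hexahydronaphthalen-1(4H)-one
Conditions: 9-mesityl-10-phenylacridinium tetrafluoroborate (5 mol %), PhSSPh (10 mol %), i-Pr2NEt (20 mol %), CF3CH2OH, 450 nm LEDs, 25 °C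
Reagents that add atoms: none
Why: Photoredox hydrodecarboxylation (carboxylate oxidation, loss of CO2, hydrogen-atom transfer from thiophenol to the secondary C2 radical) removes the helper and with it the C2 stereocentre.

**Step 6**
Reactants: 7 decalin enone
Product: 8 (4aS,8aS)-2,5,5,8a-tetramethyl-4a,5,6,7,8,8a-hexahydronaphthalene-1,4-dione
Conditions: Pd(OH)2/C (5 mol %), t-BuOOH (5 equiv), K2CO3 (0.25 equiv), CH2Cl2, 4 °C
Reagents that add atoms: tert-butyl hydroperoxide, CC(C)(C)OO
Why: Peroxide-based γ-oxidation of an enone to the ene-1,4-dione, which should take place at C6, the only γ-CH2 (C10 is quaternary), and so installs the C6 oxygen.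

**Step 7**
Reactants: 8 ene-dione
Product: 9 (2R,4aS,8aS)-2,5,5,8a-tetramethyloctahydronaphthalene-1,4-dione (8α-methyl, trans-fused)
Conditions: Zn dust, AcOH, 25 °C; then NaOMe (cat.), MeOH, 25 °C
Reagents that add atoms: none
Why: Zinc/acetic acid reduction of the ene-1,4-dione C7=C8 bond; C8 (α to the C9 ketone) should equilibrate to the equatorial 8α-methyl epimer and C5 (α to the C6 ketone) should stay trans-fused.

**Step 8**
Reactants: 9 saturated 6,9-dione
Product: 10 6β-hydroxy-4,4,8α,10β-tetramethyl-5α-decalin-9-one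
Conditions: NaBH4 (1 equiv), MeOH/CH2Cl2, −30 °C
Reagents that add atoms: none
Why: Borohydride reduction of the less hindered C6 ketone (C9 is flanked by quaternary C10 and the C8 methine), with hydride delivered from the α-face because the β-face of C6 is blocked by the syn-axial C19 and C20 methyls, which should give the axial 6β-alcohol.

**Step 9**
Reactants: 10 6β-hydroxy-9-ketone
Product: 11 4,4,8α,10β-tetramethyl-9-methylidene-5α-decalin-6β-ol
Conditions: Ph3PCH3Br (4 equiv), KOt-Bu (4 equiv), toluene, 90 °C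
Reagents that add atoms: methyltriphenylphosphonium bromide, C[P+](c1ccccc1)(c1ccccc1)c1ccccc1.[Br-]
Why: Wittig methylenation under the hot tert-butoxide conditions that serve for strongly hindered ketones, with the 6-hydroxyl carried as its alkoxide and C8 already in its stable configuration.

**Step 10**
Reactants: 11 9(11)-alkene
Product: 12 9α,11-epoxy-4,4,8α,10β-tetramethyl-5α-decalin-6β-ol (spiro-oxirane, O on the α-face, C11 β)
Conditions: mCPBA, NaHCO3, CH2Cl2, 0 °C
Reagents that add atoms: 3-chloroperoxybenzoic acid, OOC(=O)c1cccc(Cl)c1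
Why: Prilezhaev epoxidation of the exocyclic alkene from the α-face, anti to the adjacent axial C10 methyl, which should set C9 with oxygen α and C11 β.

**Step 11**
Reactants: 12 9α,11-epoxide; 13 3-methylbut-3-en-1-ol
Product: 14 labd-13(16)-ene-6β,9α,15-triol (8α-methyl)
Conditions: 13 (4 equiv), n-BuLi (8 equiv), TMEDA, Et2O, 0 to 25 °C; then 12, THF, 0 to 40 °C; aq. NH4Cl
Reagents that add atoms: none
Why: SN2 opening of the 2,2-disubstituted oxirane at its CH2 carbon (C11) by the allyl-type dianion of 13; the C9–O bond is not touched, so the 9α-hydroxyl configuration from step 10 is kept.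

**Step 12**
Reactants: 14 triol alkene
Product: 16 (13R)-9α,13-epoxylabdane-6β,15,16-triol, via 13,16-epoxide 15 (not isolated)
Conditions: VO(Oi-Pr)3 (5 mol %), C2-symmetric chiral bishydroxamic acid ligand (6 mol %, the enantiomer that gives the 13S epoxide), cumene hydroperoxide, toluene, 0 °C; then camphorsulfonic acid (5 mol %), CH2Cl2, 0 °C
Reagents that add atoms: cumene hydroperoxide, CC(C)(OO)c1ccccc1
Why: Hydroxyl-directed asymmetric epoxidation of the homoallylic alcohol (vanadium–bishydroxamic acid catalysis) should set the (13S)-epoxide under catalyst control, and the 9α-hydroxyl then opens it 5-exo-tet at the tertiary C13 with inversion to give the (13R)-spiro ether.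

**Step 13**
Reactants: 16 spiro ether triol
Product: 17 (13R)-9α,13-epoxy-6β-hydroxylabdan-15,16-olide
Conditions: TEMPO (20 mol %), PhI(OAc)2 (2.5 equiv), CH2Cl2, 25 °C
Reagents that add atoms: none
Why: Oxoammonium (TEMPO) oxidative lactonisation of the 1,4-diol; the unhindered C15 alcohol should be oxidised before the neopentyl C16 alcohol, the aldehyde closes to the lactol and is oxidised on, and the hindered secondary 6β-hydroxyl is left alone.

**Step 14**
Reactants: 17 lactone
Product: 18 (13R)-9α,13:15,16-diepoxylabdane-6β,15-diol (lactol, C15 epimers)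
Conditions: i-Bu2AlH (2.5 equiv), CH2Cl2, −78 °C; aq. potassium sodium tartrate
Reagents that add atoms: none
Why: Half-reduction of a γ-lactone to the lactol with i-Bu2AlH at low temperature, the extra equivalent being taken up by the 6-hydroxyl.

**Step 15**
Reactants: 18 lactol
Product: 20 (13R)-9α,13:15,16-diepoxylabd-14-en-6β-ol, via lactol mesylate 19 (not isolated)
Conditions: MsCl (1.2 equiv), Et3N (5 equiv), CH2Cl2, −40 to 25 °C
Reagents that add atoms: none
Why: Sulfonylation of the anomeric hydroxyl and base-mediated elimination (dehydration of a 2-deoxy lactol to the cyclic enol ether), which can only give C14=C15 because C13 is quaternary; the basic medium should protect the acid-labile spiro enol ether and the congested axial 6β-hydroxyl should not be sulfonylated.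

**Step 16**
Reactants: 20 dihydrofuran alcohol
Product: 21 (13R)-9α,13:15,16-diepoxylabd-14-en-6β-yl acetate (CNP0242014.1)
Conditions: Ac2O, DMAP, Et3N, CH2Cl2, 40 °C
Reagents that add atoms: acetic anhydride, CC(=O)OC(C)=O
Why: DMAP-catalysed acylation of the hindered axial alcohol under basic conditions, which the enol ether should tolerate.

**Compound list**
1 | (R)-(−)-carvone | C1C=C(C)C(=O)C[C@@H]1C(C)=C | starting material
2 | (5R,6S)-2,6-dimethyl-5-(prop-1-en-2-yl)cyclohex-2-en-1-one (major epimer) | C1C=C(C)C(=O)[C@@H](C)[C@@H]1C(C)=C | intermediate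
3 | methyl 2-(bromomethyl)prop-2-enoate | C=C(CBr)C(=O)OC | starting material
4 | methyl 2-{[(1S,6S)-1,3-dimethyl-2-oxo-6-(prop-1-en-2-yl)cyclohex-3-en-1-yl]methyl}prop-2-enoate | C1C=C(C)C(=O)[C@@](C)(CC(=C)C(=O)OC)[C@@H]1C(C)=C | intermediate
5 | methyl (4aS,8aS)-4,4,7,8a-tetramethyl-8-oxo-1,2,3,4,4a,5,8,8a-octahydronaphthalene-2-carboxylate (C2 epimers) | C1C=C(C)C(=O)[C@@]2(C)CC(C(=O)OC)CC(C)(C)[C@H]12 | intermediate
6 | (4aS,8aS)-4,4,7,8a-tetramethyl-8-oxo-1,2,3,4,4a,5,8,8a-octahydronaphthalene-2-carboxylic acid (C2 epimers) | C1C=C(C)C(=O)[C@@]2(C)CC(C(=O)O)CC(C)(C)[C@H]12 | intermediate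
7 | (4aS,8aS)-2,5,5,8a-tetramethyl-4a,5,6,7,8,8a-hexahydronaphthalen-1(4H)-one | C1C=C(C)C(=O)[C@@]2(C)CCCC(C)(C)[C@H]12 | intermediate
8 | (4aS,8aS)-2,5,5,8a-tetramethyl-4a,5,6,7,8,8a-hexahydronaphthalene-1,4-dione | O=C1C=C(C)C(=O)[C@@]2(C)CCCC(C)(C)[C@H]12 | intermediate
9 | (2R,4aS,8aS)-2,5,5,8a-tetramethyloctahydronaphthalene-1,4-dione | O=C1C[C@@H](C)C(=O)[C@@]2(C)CCCC(C)(C)[C@H]12 | intermediate
10 | 6β-hydroxy-4,4,8α,10β-tetramethyl-5α-decalin-9-one | O[C@@H]1C[C@@H](C)C(=O)[C@@]2(C)CCCC(C)(C)[C@H]12 | intermediate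
11 | 4,4,8α,10β-tetramethyl-9-methylidene-5α-decalin-6β-ol | O[C@@H]1C[C@@H](C)C(=C)[C@@]2(C)CCCC(C)(C)[C@H]12 | intermediate
12 | 9α,11-epoxy-4,4,8α,10β-tetramethyl-5α-decalin-6β-ol | O[C@@H]1C[C@@H](C)[C@]3(CO3)[C@@]2(C)CCCC(C)(C)[C@H]12 | intermediate
13 | 3-methylbut-3-en-1-ol | CC(=C)CCO | starting material
14 | labd-13(16)-ene-6β,9α,15-triol | O[C@@H]1C[C@@H](C)[C@](O)(CCC(=C)CCO)[C@@]2(C)CCCC(C)(C)[C@H]12 | intermediate
15 | (13S)-13,16-epoxylabdane-6β,9α,15-triol | O[C@@H]1C[C@@H](C)[C@](O)(CC[C@@]4(CO4)CCO)[C@@]2(C)CCCC(C)(C)[C@H]12 | intermediate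
16 | (13R)-9α,13-epoxylabdane-6β,15,16-triol | O[C@@H]1C[C@@H](C)[C@]2(CC[C@](CO)(CCO)O2)[C@@]2(C)CCCC(C)(C)[C@H]12 | intermediate
17 | (13R)-9α,13-epoxy-6β-hydroxylabdan-15,16-olide | O[C@@H]1C[C@@H](C)[C@]2(CC[C@]3(CC(=O)OC3)O2)[C@@]2(C)CCCC(C)(C)[C@H]12 | intermediate
18 | (13R)-9α,13:15,16-diepoxylabdane-6β,15-diol (C15 epimers) | O[C@@H]1C[C@@H](C)[C@]2(CC[C@]3(CC(O)OC3)O2)[C@@]2(C)CCCC(C)(C)[C@H]12 | intermediate
19 | 15-O-methanesulfonate of 18 | O[C@@H]1C[C@@H](C)[C@]2(CC[C@]3(CC(OS(C)(=O)=O)OC3)O2)[C@@]2(C)CCCC(C)(C)[C@H]12 | intermediate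
20 | (13R)-9α,13:15,16-diepoxylabd-14-en-6β-ol | O[C@@H]1C[C@@H](C)[C@]2(CC[C@]3(C=COC3)O2)[C@@]2(C)CCCC(C)(C)[C@H]12 | intermediate
21 | (13R)-9α,13:15,16-diepoxylabd-14-en-6β-yl acetate | CC(=O)O[C@@H]1C[C@@H](C)[C@]2(CC[C@]3(C=COC3)O2)[C@@]2(C)CCCC(C)(C)[C@H]12 | target

**Totals**
Total step count: 16. Longest linear sequence: 16 steps (1 to 21); 3 and 13 are bought and enter directly.

**Steps most likely to fail**

Step 12. The risk is loss of facial control in the oxygen transfer to C13=C16, because the tertiary 9-hydroxyl can compete with the primary 15-hydroxyl as the directing group; both C13 epimers would then form. The fallback sets out from 12 and returns at 20, using an allylic alcohol so that a titanium–tartrate epoxidation sets C13.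
- Opening of 12 with the dianion of 2-methylprop-2-en-1-ol (n-BuLi, TMEDA) should give 15-norlabd-13(14)-ene-6β,9α,16-triol F5.
- Sharpless asymmetric epoxidation (Ti(Oi-Pr)4, D-(−)-diethyl tartrate, t-BuOOH, −20 °C) should give (13R)-13,14-epoxy-15-norlabdane-6β,9α,16-triol F6.
- TBSCl/imidazole should silylate only the primary hydroxyl, giving the 16-O-TBS ether of the epoxy triol F7.
- Camphorsulfonic acid should close the spiro ring by attack of the 9α-hydroxyl at C13 with inversion, giving 16-O-TBS-9α,13-epoxy-15-norlabdane-6β,14,16-triol F8.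
- TEMPO/PhI(OAc)2 should give the 14-aldehyde of the spiro ether F9.
- Dimethyl (1-diazo-2-oxopropyl)phosphonate with K2CO3 in MeOH (Ohira–Bestmann) should give 16-O-TBS-9α,13-epoxylabd-14-yne-6β,16-diol F10.
- Bu4NF should give 9α,13-epoxylabd-14-yne-6β,16-diol F11.
- Mo(CO)6/Et3N under irradiation should cycloisomerise this but-3-yn-1-ol to the 2,3-dihydrofuran 20.

Step 11. The risk is base-induced anti-elimination across C8–C9, which opens the oxirane to the 8-en-11-ol, or no attack at the congested neopentyl C11. The fallback sets out from 12 and returns at 14, forming the C11–C12 bond by a neutral radical reaction.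
- LiI/AcOH in THF should open the oxirane to 11-iodo-4,4,8α,10β-tetramethyl-5α-decalin-6β,9α-diol F3.
- The dianion of 13 with Bu3SnCl should give 3-[(tributylstannyl)methyl]but-3-en-1-ol F4.
- Keck radical allylation of the iodohydrin with the stannane (AIBN, benzene, 80 °C) should give 14.

Step 3. The risk is hydrogen-atom transfer to the acrylate, or quenching of the C4 radical before the 6-endo closure, which would simply reduce the isopropenyl group. The fallback sets out from 2 and returns at 7, closing the same C3–C4 bond by a cationic route and bypassing 4 to 6.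
- Alkylation of the enolate of 2 with allyl bromide (LiN(i-Pr)2, THF) should give (5S,6S)-2,6-dimethyl-6-(prop-2-en-1-yl)-5-(prop-1-en-2-yl)cyclohex-2-en-1-one F1.
- Anhydrous HCl with SnCl4 in CH2Cl2 at −78 °C should protonate the isopropenyl group; the C4 cation is captured 6-endo by the terminal allyl carbon and chloride traps the secondary C2 cation, giving (4aS,8aS)-7-chloro-2,5,5,8a-tetramethyl-4a,5,6,7,8,8a-hexahydronaphthalen-1(4H)-one F2.
- Bu3SnH/AIBN should remove the chlorine and give 7.

**Further compounds**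
F1 | step 3 | (5S,6S)-2,6-dimethyl-6-(prop-2-en-1-yl)-5-(prop-1-en-2-yl)cyclohex-2-en-1-one | C1C=C(C)C(=O)[C@@](C)(CC=C)[C@@H]1C(C)=C
F2 | step 3 | (4aS,8aS)-7-chloro-2,5,5,8a-tetramethyl-4a,5,6,7,8,8a-hexahydronaphthalen-1(4H)-one (C7 epimers) | C1C=C(C)C(=O)[C@@]2(C)CC(Cl)CC(C)(C)[C@H]12
F3 | step 11 | 11-iodo-4,4,8α,10β-tetramethyl-5α-decalin-6β,9α-diol | O[C@@H]1C[C@@H](C)[C@](O)(CI)[C@@]2(C)CCCC(C)(C)[C@H]12
F4 | step 11 | 3-[(tributylstannyl)methyl]but-3-en-1-ol | CCCC[Sn](CCCC)(CCCC)CC(=C)CCO
F5 | step 12 | 15-norlabd-13(14)-ene-6β,9α,16-triol | O[C@@H]1C[C@@H](C)[C@](O)(CCC(=C)CO)[C@@]2(C)CCCC(C)(C)[C@H]12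
F6 | step 12 | (13R)-13,14-epoxy-15-norlabdane-6β,9α,16-triol | O[C@@H]1C[C@@H](C)[C@](O)(CC[C@@]4(CO)CO4)[C@@]2(C)CCCC(C)(C)[C@H]12
F7 | step 12 | 16-O-TBS ether of the epoxy triol | O[C@@H]1C[C@@H](C)[C@](O)(CC[C@@]4(CO[Si](C)(C)C(C)(C)C)CO4)[C@@]2(C)CCCC(C)(C)[C@H]12
F8 | step 12 | 16-O-TBS-9α,13-epoxy-15-norlabdane-6β,14,16-triol | O[C@@H]1C[C@@H](C)[C@]2(CC[C@](CO[Si](C)(C)C(C)(C)C)(CO)O2)[C@@]2(C)CCCC(C)(C)[C@H]12
F9 | step 12 | 14-aldehyde of the spiro ether | O[C@@H]1C[C@@H](C)[C@]2(CC[C@](CO[Si](C)(C)C(C)(C)C)(C=O)O2)[C@@]2(C)CCCC(C)(C)[C@H]12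
F10 | step 12 | 16-O-TBS-9α,13-epoxylabd-14-yne-6β,16-diol | O[C@@H]1C[C@@H](C)[C@]2(CC[C@](CO[Si](C)(C)C(C)(C)C)(C#C)O2)[C@@]2(C)CCCC(C)(C)[C@H]12
F11 | step 12 | 9α,13-epoxylabd-14-yne-6β,16-diol | O[C@@H]1C[C@@H](C)[C@]2(CC[C@](CO)(C#C)O2)[C@@]2(C)CCCC(C)(C)[C@H]12
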